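Its constants come from no measurement; what happens was integrated by code.

The constants 30 M⁻¹ s⁻¹ and 0.12 s⁻¹ are where we would start on your quick number, and they already put a question mark on your hunch that links keep forming faster than rings to the end.

all flasks: first end groups 0.010 M; second end groups 0.0105 M; time 4.0 s
- Monday's: protic impurity 0.100 mM
- Wednesday's: protic impurity 0.200 mM
- Sunday's: protic impurity 0.400 mM
- Thursday's: protic impurity 0.800 mM
- Tuesday's: protic impurity 1.50 mM

    first end groups + second end groups → rings, rate k1*[first end groups] as long as [second end groups] is above zero (k1 = 0.12 s⁻¹)
    crystals ⇌ links, rate k2*(cs2 - [links]) while solid is left; crystals form when [links] > cs2 (cs2 = 8.9 mM, k2 = 12 s⁻¹)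
    first end groups + second end groups → links (k3 = 30 M⁻¹ s⁻¹)
    first end groups + protic impurity → quenched substrate (k4 = 200 M⁻¹ s⁻¹)

- for links the crystals are counted in
- as a solid, counted per litre of solution: crystals
- "hardly changes" means that all values lie within two and a half points (for a concentration: within two and a half percent of the largest)
- run time (Monday's): 4.0 s

1. amount of links at the end, in percent of the first end groups charged for Monday's, Wednesday's, Sunday's, Thursday's, Tuesday's, in this order
2. the course of these numbers from the first flask to the last (falls, then rises / rises all the way / falls all the way / rises, then falls / hardly changes)

Both steps spend one first end group and one second end group, so links and rings form in the ratio of their rates. With second end groups at full charge that ratio is 2.62, which we call the link lead, a selectivity factor; multiplied by the fraction of second end groups left, it gives the running lead.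

For Monday's flask we go round by hand, setting the impurity aside for now. Holding second end groups at full charge, first end groups decay at 0.435 s⁻¹, so 82.4 % of them are used in 4.0 s. That use puts the mean fraction of second end groups at 60.7 %, not at full charge. Putting this back in gives 71.2 % used and a mean fraction of 66.1 %, and once more gives 73.1 % used. Links take their share of that, about 46.4 % of the first end groups charged. The running lead at the end comes to 0.798, below one, so we expect rings to be forming faster than links by then, against your hunch.

With first end groups at full charge the impurity disappears at 2.00 s⁻¹, faster than the 0.435 s⁻¹ of first end groups, so in this estimate we count its whole charge as quenched. That is 1.00 % of the first end groups in Monday's flask and 15.0 % in Tuesday's, and links should fall along the row.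

The forecast gives 43.3 %, 43 %, 42.6 %, 41.6 % and 39.8 %, a course that falls all the way, on the ground that “Quenching removes first end groups”. Its Monday figure stands below our 46.4 %.

The simulation gives 43.3 %, 43.0 %, 42.6 %, 41.6 % and 39.8 %, a row that falls all the way, as the forecast has it. In Monday's flask at 4.00 s, the half-life of first end groups by the link step is 6.5 s, longer than the 5.8 s by the ring step, and the link lead of 2.62 times the 34 % of second end groups left is 0.891. In Tuesday's flask at 4.00 s, 41 % of second end groups is left, which makes the running lead 1.07, higher than Monday's.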